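In the closed grey flask, solid substrate feeds a solution in which dissolved substrate can pair with itself or meet reagent. You must decide which change goes on the next run.

the same everywhere: solid substrate 1.2 M
- grey: reagent 1.8 M; the very flask that is asked about, followed so far
- violet: reagent 1.2 M; run made earlier
- flask: reagent 1.80 M; time 20 h

- grey (time / h: target / %, dissolved substrate / %): 0.833: 1, 20; 2.00: 5, 9; 4.00: 2, 3; 10.0: 6, 3
- violet (time / h: target / %, dissolved substrate / %): 2.00: 2, 9; 5.00: 3, 4; 10.0: 1, 1; 15.0: 4, 3

(scatter of a reading: 1.5 percentage points)

- percentages count the solid substrate that a species holds: one side product or self-condensation product counts as two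
- solid, in amounts per volume of the solution: solid substrate
- the numbers in the tables scatter with a standard deviation of 1.5 percentage points
- what may be going on: solid substrate <-> dissolved substrate; dissolved substrate + reagent -> target; 2 dissolved substrate -> side product; 2 solid substrate -> self-condensation product; reagent <-> dormant form
- at the start none of the solid substrate is in solution
- dissolved substrate means what is dissolved; the solid is not counted in it

1. target at 20 h, in percent of the solid substrate charged
2. concentration of dissolved substrate in solution at 10 h, in percent of saturation
3. the change that raises the amount of target at 20 h, in percent of the solid substrate charged most ("none" if none brings more than 2 percentage points) (Monday's / Wednesday's / Friday's / none)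
4. amount of target at 20 h, in percent of the solid substrate charged, after Monday's

- Monday's: doubling the dissolution coefficient of the solid substrate, all else as stated
- Wednesday's: doubling the amount of reagent, all else as stated
- Friday's: doubling the solubility of the solid substrate, all else as stated

My reckoning, read from the grey readings, each scattering by 1.5 percentage points:

1. Target per dissolved substrate: the 6% of target at 10.0 h, divided by the area under the dissolved readings, gives 0.109 h⁻¹.

2. Pairing: the rise of the reciprocal of c(dissolved substrate) between the first two readings gives 4.36 M⁻¹ h⁻¹.

3. Their ratio, 0.0249 M, is c_cross, the level of c(dissolved substrate) at which the two routes run equally, a selectivity factor with the unit of a concentration.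

4. Integrating both losses with these two coefficients held, a batch c_in passing through solution leaves c(target) equal to c_cross times the logarithm of one plus c_in/c_cross.

5. With the first reading as c_in, grey gives 4.90%. With the whole charge as c_in, it gives 8.08%.

6. Doubling reagent, taken to double c_cross, gives 7.31%, a gain of 2.4 points, over the 2 points mark. Doubling c_in, my stand-in for Monday's, gives 6.24%, a gain of 1.3 points, under that mark. So I would charge Wednesday's.

The forecast says 6.5%, 8%, Wednesday's and 7.5%, on the ground that “Doubling reagent nearly doubles target”. Its Monday figure stands above my 6.24%.

The grey flask gives 5.95%, 2.21%, Wednesday's and 7.51%. Wednesday's gains 5 points, Monday's 1.6 points and Friday's 1.9 points.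

    solid substrate ⇌ dissolved substrate, rate k1*(cs1 - [dissolved substrate]) while solid is left; crystals form when [dissolved substrate] > cs1 (solubility = 0.650 M, k = 0.788 h⁻¹)
    dissolved substrate + reagent → target (k = 0.457 M⁻¹ h⁻¹)
    2 dissolved substrate → side product (k = 3.02 M⁻¹ h⁻¹)
    2 solid substrate → self-condensation product (k = 0.919 M⁻¹ h⁻¹)
    reagent ⇌ dormant form (K = 16.1, k = 2.16 h⁻¹)

Self-condensation product holds 52.7% in the grey flask at 20.0 h, so take c_in as the remainder, 0.568 M. The c_cross of 0.0249 M then gives 6.58% against the 5.95% found, which is 0.0714 M of c(target). Now charge 0.30 M of solid substrate, with reagent unchanged. Self-condensation product holds 9.90% there, so c_in is 0.270 M, and the same c_cross gives 20.5%. That neighbouring flask gives 0.0567 M of c(target), which is 18.9% of its charge.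

Readings and results were computed for an exercise.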